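**Plan**

1. Side-chain numbering: C1' = ArOCH2, C2' = oxirane CH, C3' = oxirane C(CH3), C4' = CH2, C5' = lactone CH–O, C6' = CH2, C7' = C(OH)CH3, C8' = lactone C=O.
2. Cuts, last-made bond first: the O–C1' aryl ether (umbelliferone), the oxirane oxygen on C2'=C3', the lactone O–C8' bond (the acid stays masked with the C7' hydroxyl as an acetonide), the C2'=C3' double bond, and C4'–C5' (methallyl onto an aldehyde from (R)-citramalic acid).
3. Enabling feature: the oxygens on C1' and C5' are 1,5-related across C2'=C3', and C1' is cis to C4' on the oxirane. One silicon bridging both oxygens puts the alkene into an eight-membered 1,3-dioxa-2-silacyclooctene, which can hold the trisubstituted alkene only as Z.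
4. Forward order: dioxolanone ring (mask for C7'/C8') → C4'–C5' bond → silaketal ring by metathesis → tether off and γ-lactone ring closed in one operation → oxirane ring → coumarin joined last.
5. Stereochemistry: C7' from (R)-citramalic acid; C5' from reagent-controlled methallylboration (isopinocampheyl groups of the (+)-α-pinene series); alkene geometry from the ring; C2'/C3' from Sharpless epoxidation with L-(+)-diethyl tartrate, cis because the alkene is Z.

Key step: step 6

Remark: (R)-citramalic acid, (−)-Ipc2BOMe, L-(+)-diethyl tartrate, allyl alcohol, dichlorodiisopropylsilane and umbelliferone are taken as commercial. The SMILES strings fix the configurations; C5' keeps one geometry throughout, but its descriptor changes from S to R at the epoxidation because the ranking of C4' and C6' reverses.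

**Route**

Step 1
Reactants: 1 (R)-citramalic acid
Product: 2 2-[(4R)-2,2,4-trimethyl-5-oxo-1,3-dioxolan-4-yl]acetic acid
Conditions: 2,2-dimethoxypropane, TsOH·H2O (cat.), acetone, rt
Reagents that add atoms: 2,2-dimethoxypropane, COC(C)(C)OC
Why: Acid-catalysed transacetalisation closes the five-membered 1,3-dioxolan-4-one on the tertiary hydroxyl and its own α-carboxyl in preference to the six-membered alternative, which leaves the CH2CO2H arm free and does not touch C7'.

Step 2
Reactants: 2 2-[(4R)-2,2,4-trimethyl-5-oxo-1,3-dioxolan-4-yl]acetic acid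
Product: 3 (5R)-5-(2-hydroxyethyl)-2,2,5-trimethyl-1,3-dioxolan-4-one
Conditions: BH3·SMe2, THF, 0 °C to rt; MeOH quench, no acid
Reagents that add atoms: none
Why: Chemoselective borane reduction takes the free carboxylic acid through its acyloxyborane much faster than the ester-type carbonyl of the dioxolanone, and the acid-free quench keeps the γ-hydroxy dioxolanone from lactonising.

Step 3
Reactants: 3 (5R)-5-(2-hydroxyethyl)-2,2,5-trimethyl-1,3-dioxolan-4-one
Product: 4 2-[(4R)-2,2,4-trimethyl-5-oxo-1,3-dioxolan-4-yl]acetaldehyde
Conditions: Dess–Martin periodinane, NaHCO3, CH2Cl2, 0 °C to rt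
Reagents that add atoms: none
Why: Dess–Martin oxidation under bicarbonate buffer stops at the aldehyde and is neither acidic enough to lactonise 3 nor basic enough to eliminate the β-oxygen of 4.

Step 4
Reactants: 4 2-[(4R)-2,2,4-trimethyl-5-oxo-1,3-dioxolan-4-yl]acetaldehyde
Product: 6 (5R)-5-[(2S)-2-hydroxy-4-methylpent-4-en-1-yl]-2,2,5-trimethyl-1,3-dioxolan-4-one, via diisopinocampheylborinate 5 (not isolated)
Conditions: (−)-Ipc2BOMe, CH2=C(CH3)CH2MgCl, Et2O, −78 °C to rt; then 4, −78 °C; then pH 7 phosphate buffer, MeOH, 30% H2O2, 0 °C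
Reagents that add atoms: methallylmagnesium chloride, CC(=C)C[Mg]Cl (delivered as B-methallyldiisopinocampheylborane, CC(=C)CB([C@@H]1C[C@@H]2C[C@H]([C@H]1C)C2(C)C)[C@@H]1C[C@@H]2C[C@H]([C@H]1C)C2(C)C)
Why: Brown asymmetric methallylboration runs through a closed chair six-membered transition state in which the isopinocampheyl groups of the (+)-α-pinene series send the methallyl group to the Si face of the aldehyde (5'S, the same sense as benzaldehyde giving the S alcohol), reagent control overriding the weak 1,3-bias of quaternary C7', and buffered peroxide cleaves the borinate without exposing the C5' hydroxyl to base.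

Step 5
Reactants: 6 (5R)-5-[(2S)-2-hydroxy-4-methylpent-4-en-1-yl]-2,2,5-trimethyl-1,3-dioxolan-4-one; 7 dichlorodiisopropylsilane; 8 allyl alcohol
Product: 10 (5R)-5-[(2S)-4-methyl-2-{[di(propan-2-yl)(prop-2-en-1-yloxy)silyl]oxy}pent-4-en-1-yl]-2,2,5-trimethyl-1,3-dioxolan-4-one, via chlorosilyl ether 9 (not isolated)
Conditions: 7 (3 equiv), imidazole, CH2Cl2, 0 °C; excess 7 removed in vacuo; then 8, imidazole, CH2Cl2, 0 °C to rt
Reagents that add atoms: none
Why: Stepwise nucleophilic substitution at silicon (silyl ether formation) puts the hindered C5' hydroxyl once on the excess dichlorosilane and then lets unhindered allyl alcohol displace the second chloride, with imidazole as a mild HCl acceptor of the kind γ-hydroxy dioxolanones tolerate.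

Step 6
Reactants: 10 (5R)-5-[(2S)-4-methyl-2-{[di(propan-2-yl)(prop-2-en-1-yloxy)silyl]oxy}pent-4-en-1-yl]-2,2,5-trimethyl-1,3-dioxolan-4-one
Product: 11 (5Z,8S)-6-methyl-2,2-di(propan-2-yl)-8-{[(4R)-2,2,4-trimethyl-5-oxo-1,3-dioxolan-4-yl]methyl}-1,3-dioxa-2-silacyclooct-5-ene
Conditions: second-generation Grubbs catalyst (H2IMes)(PCy3)Cl2Ru=CHPh (10 mol %, two portions), 1,4-benzoquinone (10 mol %), toluene (0.003 M), 80 °C, Ar sparge
Reagents that add atoms: none
Why: The ruthenium benzylidene first exchanges onto the unhindered allyloxy alkene, and the new alkylidene on C2' adds across the tethered 1,1-disubstituted methallyl alkene to give a ruthenacyclobutane whose cycloreversion forms C2'=C3' and a ruthenium methylidene, the two lost CH2 groups leaving as ethylene. The closest known reaction type is temporary silicon-tethered ring-closing metathesis of bis-alkoxysilanes, in which seven- and eight-membered silaketals with trisubstituted alkenes have been closed by this catalyst class. The one ring formed, the eight-membered 1,3-dioxa-2-silacyclooct-5-ene, closes by intramolecular metathesis between the two terminal alkenes, helped by the long Si–O bonds and the angle compression from the two isopropyl groups on silicon. No stereocentre is created, and C5' and C7' are spectators. The selectivity needed is alkene geometry, and the ring secures it because it can hold the trisubstituted alkene only with C1' and C4' cis; high dilution, ethylene removal and the bulky silicon substituents favour cyclisation over oligomerisation, benzoquinone suppresses allyl ether isomerisation, and the dioxolanone is inert to the catalyst.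

Step 7
Reactants: 11 (5Z,8S)-6-methyl-2,2-di(propan-2-yl)-8-{[(4R)-2,2,4-trimethyl-5-oxo-1,3-dioxolan-4-yl]methyl}-1,3-dioxa-2-silacyclooct-5-ene
Product: 13 (3R,5S)-3-hydroxy-5-[(2Z)-4-hydroxy-2-methylbut-2-en-1-yl]-3-methyloxolan-2-one, via dioxolanone diol 12 (not isolated)
Conditions: Bu4NF (2.5 equiv), THF, 0 °C to rt; then water
Reagents that add atoms: none
Why: Fluoride cleaves both Si–O bonds (desilylation), and the released C5' alkoxide attacks the activated dioxolanone carbonyl C8' in a 5-exo-trig acyl transfer that expels acetone (translactonisation), so the C5'–O bond and its configuration are kept and the primary allylic alcohol is left free.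

Step 8
Reactants: 13 (3R,5S)-3-hydroxy-5-[(2Z)-4-hydroxy-2-methylbut-2-en-1-yl]-3-methyloxolan-2-one
Product: 14 (3R,5R)-3-hydroxy-5-{[(2R,3S)-3-(hydroxymethyl)-2-methyloxiran-2-yl]methyl}-3-methyloxolan-2-one
Conditions: Ti(OiPr)4 (1.0 equiv), L-(+)-diethyl tartrate (1.2 equiv), t-BuOOH (2 equiv, decane), 4 Å molecular sieves, CH2Cl2, −25 °C; then 10% aq. tartaric acid, 0 °C
Reagents that add atoms: tert-butyl hydroperoxide, CC(C)(C)OO
Why: Sharpless asymmetric epoxidation delivers the peroxide oxygen to the allylic alcohol bound to the titanium tartrate, L-(+)-diethyl tartrate setting C2' as S in the same sense as for nerol, and the Z alkene passes stereospecifically into the cis oxirane with C3' as R.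

Step 9
Reactants: 14 (3R,5R)-3-hydroxy-5-{[(2R,3S)-3-(hydroxymethyl)-2-methyloxiran-2-yl]methyl}-3-methyloxolan-2-one; 15 umbelliferone
Product: 16 7-{[(2S,3R)-3-{[(2R,4R)-4-hydroxy-4-methyl-5-oxooxolan-2-yl]methyl}-3-methyloxiran-2-yl]methoxy}-2H-chromen-2-one
Conditions: PPh3, diisopropyl azodicarboxylate, THF, 0 °C to rt
Reagents that add atoms: none
Why: Mitsunobu etherification activates the primary C1' hydroxyl as its oxyphosphonium salt, which the acidic 7-hydroxyl of umbelliferone displaces by SN2 at the unhindered CH2 without touching the oxirane, the tertiary alcohol or any stereocentre.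

**Compound list**

1 | (R)-citramalic acid, (2R)-2-hydroxy-2-methylbutanedioic acid | OC(=O)C[C@@](C)(O)C(=O)O | starting material
2 | 2-[(4R)-2,2,4-trimethyl-5-oxo-1,3-dioxolan-4-yl]acetic acid | OC(=O)C[C@@]1(C)OC(C)(C)OC1=O | intermediate
3 | (5R)-5-(2-hydroxyethyl)-2,2,5-trimethyl-1,3-dioxolan-4-one | OCC[C@@]1(C)OC(C)(C)OC1=O | intermediate
4 | 2-[(4R)-2,2,4-trimethyl-5-oxo-1,3-dioxolan-4-yl]acetaldehyde | O=CC[C@@]1(C)OC(C)(C)OC1=O | intermediate
5 | diisopinocampheylborinate of carbinol 6 (formed in the flask, not isolated) | C=C(C)C[C@H](OB([C@@H]1C[C@@H]2C[C@H]([C@H]1C)C2(C)C)[C@@H]1C[C@@H]2C[C@H]([C@H]1C)C2(C)C)C[C@@]1(C)OC(C)(C)OC1=O | intermediate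
6 | (5R)-5-[(2S)-2-hydroxy-4-methylpent-4-en-1-yl]-2,2,5-trimethyl-1,3-dioxolan-4-one | C=C(C)C[C@H](O)C[C@@]1(C)OC(C)(C)OC1=O | intermediate
7 | dichlorodiisopropylsilane | CC(C)[Si](Cl)(Cl)C(C)C | starting material
8 | allyl alcohol | C=CCO | starting material
9 | chloro(diisopropyl)silyl ether of carbinol 6 (formed in the flask, not isolated) | C=C(C)C[C@H](O[Si](Cl)(C(C)C)C(C)C)C[C@@]1(C)OC(C)(C)OC1=O | intermediate
10 | allyloxy(diisopropyl)silyl ether of carbinol 6 | C=CCO[Si](C(C)C)(C(C)C)O[C@@H](CC(C)=C)C[C@@]1(C)OC(C)(C)OC1=O | intermediate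
11 | (5Z,8S)-6-methyl-2,2-di(propan-2-yl)-8-{[(4R)-2,2,4-trimethyl-5-oxo-1,3-dioxolan-4-yl]methyl}-1,3-dioxa-2-silacyclooct-5-ene | C/C1=C/CO[Si](C(C)C)(C(C)C)O[C@H](C[C@@]2(C)OC(C)(C)OC2=O)C1 | intermediate
12 | (5R)-5-[(2S,4Z)-2,6-dihydroxy-4-methylhex-4-en-1-yl]-2,2,5-trimethyl-1,3-dioxolan-4-one (formed in the flask, not isolated) | OC/C=C(/C)C[C@H](O)C[C@@]1(C)OC(C)(C)OC1=O | intermediate
13 | (3R,5S)-3-hydroxy-5-[(2Z)-4-hydroxy-2-methylbut-2-en-1-yl]-3-methyloxolan-2-one | OC/C=C(/C)C[C@H]1C[C@@](C)(O)C(=O)O1 | intermediate
14 | (3R,5R)-3-hydroxy-5-{[(2R,3S)-3-(hydroxymethyl)-2-methyloxiran-2-yl]methyl}-3-methyloxolan-2-one | C[C@]1(C[C@H]2C[C@@](C)(O)C(=O)O2)O[C@H]1CO | intermediate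
15 | umbelliferone, 7-hydroxy-2H-chromen-2-one | O=c1ccc2ccc(O)cc2o1 | starting material
16 | 7-{[(2S,3R)-3-{[(2R,4R)-4-hydroxy-4-methyl-5-oxooxolan-2-yl]methyl}-3-methyloxiran-2-yl]methoxy}-2H-chromen-2-one | C[C@]1(C[C@H]2C[C@@](C)(O)C(=O)O2)O[C@H]1COc1ccc2ccc(=O)oc2c1 | target

**Count**

Total steps: 9. Longest linear sequence: 9 steps (from 1).

**Steps most likely to fail**

Step 6. Closure of the medium ring onto the 1,1-disubstituted alkene may be slow, so intermolecular metathesis through the allyl termini (oligomers) and ruthenium hydride isomerisation of the allyl ether could take over. The fallback shrinks the ring and moves the silicon onto carbon. It sets out from 6, which is silylated with allyl(chloro)dimethylsilane and imidazole to give the allyl(dimethyl)silyl ether F1. The same ruthenium catalyst then closes the seven-membered (Z)-1-oxa-2-silacyclohept-4-ene F2, in which silicon is bound to C1' and the ring again forces C1' cis to C4'. Tamao–Fleming oxidation (30% H2O2, KF, KHCO3, THF/MeOH) converts the Si–C1' bond into the C1' hydroxyl and breaks the Si–O bond, and the freed C5' hydroxyl closes the lactone with loss of acetone. The fallback comes back to the route at 13.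

Step 4. Facial selectivity may be poor, because the bulky borane adds slowly to the neopentyl-type aldehyde and the resident C7' centre can then make itself felt. Acyl transfer of the dioxolanone to the C5' oxygen may also set in while the boron–oxygen bond is cleaved. The fallback replaces the stoichiometric allylborane by a Lewis-acid-catalysed allylstannane addition with an open transition state (Keck allylation). It sets out from 4, which is treated with methallyltributylstannane, (S)-BINOL and Ti(OiPr)4 (2:1, 10 mol %), 4 Å molecular sieves, CH2Cl2, −20 °C; (S)-BINOL directs attack to the same Si face. The carbinol is released as its tributylstannyl ether F3, which a bicarbonate wash hydrolyses without any oxidant. The fallback comes back at 6.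

Step 8. The tertiary α-hydroxy lactone may compete with the tartrate for titanium and the Z trisubstituted alkene reacts slowly, so enantiofacial control could drop. The Lewis acid may also let the C7' hydroxyl, which is cis to the side chain on the lactone, open the new oxirane at C3'. The fallback inverts the order and epoxidises without a metal. It sets out from 13, which is joined to 15 under Mitsunobu conditions (PPh3, diisopropyl azodicarboxylate, THF) to give the (Z)-allyl coumarinyl ether F4. Shi epoxidation then follows with the L-fructose-derived enantiomer of the Shi ketone, Oxone (2KHSO5·KHSO4·K2SO4), K2CO3 buffer near pH 8, MeCN/dimethoxymethane/water, 0 °C. This ketone enantiomer is chosen because the D-fructose ketone gives R,R epoxides from trans alkenes, which maps onto the wrong face here. The electron-poor coumarin alkene should not react, and the fallback comes back at 16.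

**Further compounds**

F1 | step 6 | allyl(dimethyl)silyl ether of carbinol 6 | C=CC[Si](C)(C)O[C@@H](CC(C)=C)C[C@@]1(C)OC(C)(C)OC1=O
F2 | step 6 | (4Z,7S)-2,2,5-trimethyl-7-{[(4R)-2,2,4-trimethyl-5-oxo-1,3-dioxolan-4-yl]methyl}-1-oxa-2-silacyclohept-4-ene | C/C1=C/C[Si](C)(C)O[C@H](C[C@@]2(C)OC(C)(C)OC2=O)C1
F3 | step 4 | tributylstannyl ether of carbinol 6 | C=C(C)C[C@H](O[Sn](CCCC)(CCCC)CCCC)C[C@@]1(C)OC(C)(C)OC1=O
F4 | step 8 | 7-{[(2Z)-4-[(2S,4R)-4-hydroxy-4-methyl-5-oxooxolan-2-yl]-3-methylbut-2-en-1-yl]oxy}-2H-chromen-2-one | O=c1ccc2ccc(OC/C=C(/C)C[C@H]3C[C@@](C)(O)C(=O)O3)cc2o1
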